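**Plan**

1. Cuts: (a) retro-Diels–Alder across C12–C4′ and C15–C5′ of the cyclohexene gives the labdane diene aldehyde trans-communal (fragment 1) and the ring-trans 4′-formyl caryophyllene (fragment 2); (b) the decalin of fragment 1 is opened at C4–C5 and C9–C10 to an acyclic (E,E,E)-tetraenyl 2-methyl-3-oxo ester; (c) that chain is cut at C1–C2 and C11–C12.
2. Enabling feature: rings A and B form a trans-decalin whose quaternary C4 (CH3, CO2H) and C10 (CH3), C8 exocyclic methylene and equatorial C9 side chain map onto an (E,E)-1,5-diene (C5=C10, C8=C9). The chain ends in a C4 carbon alpha to an ester and to a removable C3 ketone, so one C4 radical can close ring A (C4–C5), then ring B (C9–C10), and finish by loss of a C17 hydrogen; the side-chain diene (E-C12=C13–C14=C15) is out of reach of the C8 radical.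
3. Forward order: chain assembly → ring A then ring B in one oxidative radical cascade → C3 deoxygenation with C19 reduction, reoxidation to the aldehyde → fragment 2 from (−)-caryophyllene oxide → cyclohexene by [4+2] → both aldehydes to acids.
4. Stereochemistry: C4 from an 8-phenylmenthyl ester; C5, C10, C9 from the E,E geometry through a chair–chair fold; C1′, C9′ from the chiral pool; the ring-trans C4′=C5′ bond from an epoxide → cis-epoxide → inversion sequence; C12, C4′, C5′ from an endo, suprafacial cycloaddition on the exposed face of that olefin.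

Key step: step 6

Numbering: labdane numbering for the diterpene half (C19 = ester/acid carbon on C4); caryophyllane numbering with primes for the sesquiterpene half (C12′ = carbon on C4′, C13′ = exocyclic methylene carbon).

Assumption: the (1R,2S,5R)-8-phenylmenthyl ester is taken to shield the face of the C4 radical that leads to the natural labdane series (4β-ester, 10β-methyl); if the induction has the opposite sense, the enantiomeric alcohol is used in step 1 and nothing else changes.

**Route**

Step 1
Reactants: 1 ethyl 2-methyl-3-oxobutanoate; 2 (1R,2S,5R)-(−)-8-phenylmenthol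
Product: 3 (1R,2S,5R)-8-phenylmenthyl 2-methyl-3-oxobutanoate
Conditions: DMAP (0.3 equiv), PhMe, reflux, 4 Å MS (removal of EtOH)
Reagents that add atoms: none
Why: DMAP-catalysed transesterification of a β-keto ester exchanges ethanol for the hindered secondary alcohol without touching its three stereocentres, the α-carbon of the keto ester staying a mixture of epimers that is erased later when it becomes a radical.

Step 2
Reactants: 4 but-1-en-3-yne; 5 geranyl chloride
Product: 7 (3E,6E)-α-farnesene, via alkenylalane 6 (not isolated)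
Conditions: 4, Me3Al (2 equiv), Cp2ZrCl2 (0.25 equiv), (CH2Cl)2, 0 °C → rt; then 5, Pd(PPh3)4 (3 mol %), THF, rt
Reagents that add atoms: trimethylaluminium, C[Al](C)C
Why: Negishi zirconium-catalysed carboalumination adds CH3 and Al syn across the alkyne with Al on the terminal carbon, and the zerovalent-palladium allyl–alkenyl coupling then joins C11 to C12 at the primary allylic carbon with retention of both olefin geometries.

Step 3
Reactants: 7 (3E,6E)-α-farnesene
Product: 8 (2E,6E,9E)-2,6,10-trimethyldodeca-2,6,9,11-tetraen-1-ol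
Conditions: SeO2 (0.2 equiv), t-BuOOH (3 equiv), salicylic acid (0.1 equiv), CH2Cl2, 0 °C → rt, stopped at partial conversion
Reagents that add atoms: selenium dioxide, O=[Se]=O (catalytic oxygen carrier); tert-butyl hydroperoxide, CC(C)(C)OO (stoichiometric oxygen source)
Why: Riley-type allylic oxidation (ene reaction followed by a [2,3]-shift) should attack the most electron-rich and least hindered terminal isopropylidene group and oxidise its E-methyl group, as in other polyprenyl chains, faster than it touches the internal alkene or the conjugated diene.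

Step 4
Reactants: 8 (2E,6E,9E)-2,6,10-trimethyldodeca-2,6,9,11-tetraen-1-ol
Product: 9 (2E,6E,9E)-1-bromo-2,6,10-trimethyldodeca-2,6,9,11-tetraene
Conditions: PBr3 (0.4 equiv), pyridine (0.1 equiv), Et2O, −20 °C
Reagents that add atoms: phosphorus tribromide, BrP(Br)Br
Why: SN2 displacement of the phosphite-activated primary allylic alcohol at low temperature should give the primary bromide without allylic transposition or change of olefin geometry.

Step 5
Reactants: 3 (1R,2S,5R)-8-phenylmenthyl 2-methyl-3-oxobutanoate; 9 (2E,6E,9E)-1-bromo-2,6,10-trimethyldodeca-2,6,9,11-tetraene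
Product: 10 (1R,2S,5R)-8-phenylmenthyl (6E,10E,13E)-2,6,10,14-tetramethyl-3-oxohexadeca-6,10,13,15-tetraenoate
Conditions: 3, LiN(iPr)2 (2.1 equiv), THF, −78 → 0 °C; then 9, −78 → 0 °C; AcOH quench
Reagents that add atoms: none
Why: γ-Alkylation of a β-keto ester dianion, in which the more basic γ-carbanion displaces the primary allylic bromide by SN2 and forms the C1–C2 bond without scrambling the three E double bonds.

Step 6
Reactants: 10 (1R,2S,5R)-8-phenylmenthyl (6E,10E,13E)-2,6,10,14-tetramethyl-3-oxohexadeca-6,10,13,15-tetraenoate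
Product: 11 (1R,2S,5R)-8-phenylmenthyl (4R,5R,9S,10R)-3-oxolabda-8(17),12E,14-trien-19-oate
Conditions: Mn(OAc)3·2H2O (2.2 equiv), Cu(OAc)2·H2O (1.0 equiv), degassed AcOH (0.02 M), 20 °C
Reagents that add atoms: none
Why: Mn(OAc)3 enolises the 2-methyl-3-oxo ester and electron transfer within the trivalent-manganese enolate gives the C4 radical, which adds to C5 of the C5=C10 alkene; the tertiary C10 radical then adds to C9 of the C8=C9 alkene (forming the C9–C10 bond and ring B), and the tertiary C8 radical is captured by Cu(OAc)2 and loses a C17 hydrogen by syn-β-hydride elimination to give the 8(17)-methylene. The closest known reaction type is the trivalent-manganese/divalent-copper oxidative free-radical bicyclisation of 2-methylacetoacetate-derived polyenes, including their 8-phenylmenthyl esters, that ends in an exocyclic alkene. Ring A closes by 6-endo-trig attack of C4 on C5 and ring B by 6-endo-trig attack of C10 on C9, both through chair-like transition states of the (E,E)-1,5-diene. C4 is set by the auxiliary, whose phenyl ring covers one face of the planar radical while the ester takes the axial position cis to C20 as is usual in these cyclisations; the trans C5/C10 relationship follows from the E geometry of C5=C10 in the chair–chair fold, and the equatorial C9 side chain (9α-H) from the E geometry of C8=C9. The step needs 6-endo over 5-exo closure, which the fully substituted inner alkene carbons C10 and C8 and the in-ring C3 carbonyl secure; it needs the diene to stay out, which is secured because the C8 radical could reach C12=C13 only by 4-exo or 5-endo closure and C14 or C15 only through six- or seven-membered rings that would contain the E double bond, with high dilution disfavouring intermolecular addition; and it needs exo-selective termination, which the preference of the organocopper intermediate for the least hindered β-hydrogen (CH3) should give.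

Step 7
Reactants: 11 (1R,2S,5R)-8-phenylmenthyl (4R,5R,9S,10R)-3-oxolabda-8(17),12E,14-trien-19-oate
Product: 12 C3 tosylhydrazone of 11
Conditions: TsNHNH2 (1.5 equiv), PPTS (0.1 equiv), EtOH/THF, 50 °C
Reagents that add atoms: 4-methylbenzenesulfonohydrazide, Cc1ccc(cc1)S(=O)(=O)NN
Why: Acid-catalysed condensation at the only ketone gives the tosylhydrazone, and the mild pyridinium acid should leave the exocyclic alkene, the diene and the non-enolisable C4 centre untouched.

Step 8
Reactants: 12 C3 tosylhydrazone of 11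
Product: 13 trans-communol
Conditions: LiAlH4 (6 equiv), THF, 0 °C → reflux; H2O work-up
Reagents that add atoms: none
Why: Caglioti reduction, in which hydride adds to C=N and the hydrazide anion loses sulfinate and N2 to leave C3 as CH2, while the same reagent reduces the neopentyl ester to the C19 alcohol and releases the auxiliary; isolated alkenes and the diene are inert to LiAlH4 and no stereocentre is touched.

Step 9
Reactants: 13 trans-communol
Product: 14 trans-communal
Conditions: Dess–Martin periodinane (1.3 equiv), NaHCO3, CH2Cl2, 0 °C → rt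
Reagents that add atoms: none
Why: Dess–Martin oxidation of the neopentyl primary alcohol stops at the aldehyde, which cannot epimerise because C4 is quaternary, and leaves the diene and the exocyclic alkene alone.

Step 10
Reactants: 15 (−)-caryophyllene oxide
Product: 16 (1′R,5′R,9′S)-caryophylla-4′(12′),8′(13′)-dien-5′-ol
Conditions: LiN(iPr)2 (2.5 equiv), Et2O, 0 °C → reflux; H2O work-up
Reagents that add atoms: none
Why: Base-promoted isomerisation of an epoxide to an allylic alcohol, in which the amide removes a proton of the C12′ methyl group syn to the oxirane and the C4′–O bond breaks, so that the C5′–O bond and its configuration are kept.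

Step 11
Reactants: 16 (1′R,5′R,9′S)-caryophylla-4′(12′),8′(13′)-dien-5′-ol
Product: 17 (1′R,4′S,5′R,9′S)-4′,12′-epoxycaryophyll-8′(13′)-en-5′-ol
Conditions: VO(acac)2 (3 mol %), t-BuOOH (1.5 equiv), CH2Cl2, 0 °C → rt
Reagents that add atoms: tert-butyl hydroperoxide, CC(C)(C)OO
Why: Hydroxyl-directed vanadium-catalysed epoxidation touches only the allylic 4′(12′)-alkene and should deliver oxygen to the face syn to the C5′ hydroxyl in the conformer that keeps H-5′ in the olefin plane next to C3′ (minimal A(1,2) strain, a torsion the nine-membered ring tolerates), which sets C4′.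

Step 12
Reactants: 17 (1′R,4′S,5′R,9′S)-4′,12′-epoxycaryophyll-8′(13′)-en-5′-ol
Product: 19 cis-4′,5′-epoxy 12′-silyl ether, via rearranged alkoxide 18 (not isolated)
Conditions: NaH (1.2 equiv), THF, 0 °C → rt; then TBSCl (1.3 equiv), 0 °C
Reagents that add atoms: tert-butyldimethylsilyl chloride, CC(C)(C)[Si](C)(C)Cl
Why: Payne rearrangement, in which the C5′ alkoxide opens the spiro-oxirane at C4′ with inversion (3-exo-tet) to give the more substituted epoxide and the primary alkoxide, the favoured and faster-silylating partner of the equilibrium, which is trapped as its silyl ether; inversion at C4′ makes the new 4′,5′-epoxide cis (C3′ and C6′ on one face).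

Step 13
Reactants: 19 cis-4′,5′-epoxy 12′-silyl ether
Product: 22 ring-trans 12′-silyloxy-β-caryophyllene, via hydroxyphosphine 20 (not isolated), via phosphonium betaine 21 (not isolated)
Conditions: LiPPh2 (1.5 equiv), THF, 0 °C → rt; then MeI (2.5 equiv), rt
Reagents that add atoms: none
Why: Epoxide deoxygenation with inversion of olefin geometry, in which phosphide opens the oxirane at the secondary C5′ by SN2 (anti), P-methylation gives the β-oxido phosphonium betaine, and its Wittig-type syn-elimination of Ph2MeP=O turns the cis-epoxide into the strained ring-trans C4′=C5′ olefin, as in the preparation of trans-cyclooctene from cis-cyclooctene oxide.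

Step 14
Reactants: 22 ring-trans 12′-silyloxy-β-caryophyllene
Product: 23 ring-trans 12′-hydroxy-β-caryophyllene
Conditions: Bu4NF (1.2 equiv), THF, 0 °C
Reagents that add atoms: none
Why: Fluoride-induced desilylation frees the primary allylic alcohol under conditions that should not isomerise the strained olefin.

Step 15
Reactants: 23 ring-trans 12′-hydroxy-β-caryophyllene
Product: 24 ring-trans β-caryophyllen-12′-al
Conditions: MnO2 (activated, 15 equiv), CH2Cl2, rt, dark
Reagents that add atoms: none
Why: Heterogeneous MnO2 oxidation is selective for the allylic alcohol and, being neutral and free of nucleophiles, should preserve the ring-trans geometry of the enal.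

Step 16
Reactants: 14 trans-communal; 24 ring-trans β-caryophyllen-12′-al
Product: 25 bis-aldehyde Diels–Alder adduct
Conditions: 14 (1.5 equiv), PhMe (1 M), BHT (5 mol %), 120 °C, sealed tube, Ar
Reagents that add atoms: none
Why: Thermal normal-demand Diels–Alder reaction of the strained ring-trans enal with the (E)-1,2-disubstituted diene, in which the unsubstituted terminus C15 bonds to the β-carbon C5′ and C12 to C4′ (the ortho orientation favoured by the 1-alkyl substituent and by lesser crowding at the shorter forming bond), the formyl group lies endo (Alder rule) so that C11 on C12 ends cis to it, suprafacial addition keeps C3′ and C6′ trans, and the diene adds to the olefin face that the predominant ring conformers expose (the face epoxidised in caryophyllene), which sets C12, C4′ and C5′.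

Step 17
Reactants: 25 bis-aldehyde Diels–Alder adduct
Product: 26 target CNP0330729.1
Conditions: NaClO2 (8 equiv), NaH2PO4 (8 equiv), 2-methyl-2-butene (40 equiv), t-BuOH/THF/H2O, 0 °C → rt
Reagents that add atoms: sodium chlorite, [Na+].[O-]Cl=O
Why: Pinnick oxidation converts both aldehydes, each on a quaternary carbon and therefore configurationally safe, into the carboxylic acids, the olefin scavenger intercepting HOCl before it can reach the three alkenes.

**Compound list**

1 | ethyl 2-methyl-3-oxobutanoate | CCOC(=O)C(C)C(C)=O | starting material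
2 | (1R,2S,5R)-(−)-8-phenylmenthol | O[C@@H]1C[C@H](C)CC[C@H]1C(C)(C)c1ccccc1 | starting material
3 | (1R,2S,5R)-8-phenylmenthyl 2-methyl-3-oxobutanoate (C2 epimers) | CC(=O)C(C)C(=O)O[C@@H]1C[C@H](C)CC[C@H]1C(C)(C)c1ccccc1 | intermediate
4 | but-1-en-3-yne (vinylacetylene, used as a commercial solution) | C=CC#C | starting material
5 | geranyl chloride, (2E)-1-chloro-3,7-dimethylocta-2,6-diene | ClC/C=C(\C)CCC=C(C)C | starting material
6 | dimethyl[(1E)-2-methylbuta-1,3-dien-1-yl]alane | C[Al](C)/C=C(\C)C=C | intermediate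
7 | (3E,6E)-α-farnesene | C=C/C(C)=C/C/C=C(\C)CCC=C(C)C | intermediate
8 | (2E,6E,9E)-2,6,10-trimethyldodeca-2,6,9,11-tetraen-1-ol | C=C/C(C)=C/C/C=C(\C)CC/C=C(\C)CO | intermediate
9 | (2E,6E,9E)-1-bromo-2,6,10-trimethyldodeca-2,6,9,11-tetraene | C=C/C(C)=C/C/C=C(\C)CC/C=C(\C)CBr | intermediate
10 | (1R,2S,5R)-8-phenylmenthyl (6E,10E,13E)-2,6,10,14-tetramethyl-3-oxohexadeca-6,10,13,15-tetraenoate (C2 epimers) | C=C/C(C)=C/C/C=C(\C)CC/C=C(\C)CCC(=O)C(C)C(=O)O[C@@H]1C[C@H](C)CC[C@H]1C(C)(C)c1ccccc1 | intermediate
11 | (1R,2S,5R)-8-phenylmenthyl (4R,5R,9S,10R)-3-oxolabda-8(17),12E,14-trien-19-oate (4β-axial ester, 5α-H, 9α-H, 10β-CH3) | C=C/C(C)=C/C[C@H]1C(=C)CC[C@@H]2[C@]1(C)CCC(=O)[C@]2(C)C(=O)O[C@@H]1C[C@H](C)CC[C@H]1C(C)(C)c1ccccc1 | intermediate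
12 | C3 tosylhydrazone of 11 (C=N geometry not assigned) | C=C/C(C)=C/C[C@H]1C(=C)CC[C@@H]2[C@]1(C)CCC(=NNS(=O)(=O)c1ccc(C)cc1)[C@]2(C)C(=O)O[C@@H]1C[C@H](C)CC[C@H]1C(C)(C)c1ccccc1 | intermediate
13 | trans-communol, (4S,5R,9S,10R)-labda-8(17),12E,14-trien-19-ol | C=C/C(C)=C/C[C@H]1C(=C)CC[C@@H]2[C@]1(C)CCC[C@]2(C)CO | intermediate
14 | trans-communal, (4S,5R,9S,10R)-labda-8(17),12E,14-trien-19-al | C=C/C(C)=C/C[C@H]1C(=C)CC[C@@H]2[C@]1(C)CCC[C@]2(C)C=O | intermediate
15 | (−)-caryophyllene oxide, (1′R,4′R,5′R,9′S)-4′,5′-epoxycaryophyll-8′(13′)-ene | C[C@@]12CC[C@@H]3[C@H](CC3(C)C)C(=C)CC[C@H]1O2 | starting material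
16 | (1′R,5′R,9′S)-caryophylla-4′(12′),8′(13′)-dien-5′-ol | C=C1CC[C@@H]2[C@H](CC2(C)C)C(=C)CC[C@H]1O | intermediate
17 | (1′R,4′S,5′R,9′S)-4′,12′-epoxycaryophyll-8′(13′)-en-5′-ol | O[C@@H]1CCC(=C)[C@H]2CC(C)(C)[C@@H]2CC[C@]13CO3 | intermediate
18 | sodium (1′R,4′R,5′R,9′S)-4′,5′-epoxycaryophyll-8′(13′)-en-12′-olate (cis-epoxide) | [Na+].[O-]C[C@]12CC[C@@H]3[C@H](CC3(C)C)C(=C)CC[C@H]1O2 | intermediate
19 | tert-butyldimethylsilyl ether of (1′R,4′R,5′R,9′S)-4′,5′-epoxycaryophyll-8′(13′)-en-12′-ol (cis-epoxide, C3′ and C6′ on one face) | CC(C)(C)[Si](C)(C)OC[C@]12CC[C@@H]3[C@H](CC3(C)C)C(=C)CC[C@H]1O2 | intermediate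
20 | lithium (1′R,4′R,5′S,9′S)-12′-(tert-butyldimethylsilyloxy)-5′-(diphenylphosphanyl)caryophyll-8′(13′)-en-4′-olate | CC(C)(C)[Si](C)(C)OC[C@]1([O-])CC[C@@H]2[C@H](CC2(C)C)C(=C)CC[C@@H]1P(c1ccccc1)c1ccccc1.[Li+] | intermediate
21 | P-methyl phosphonium betaine of 20 (4′-oxido, 5′-methyldiphenylphosphonio) | CC(C)(C)[Si](C)(C)OC[C@]1([O-])CC[C@@H]2[C@H](CC2(C)C)C(=C)CC[C@@H]1[P+](C)(c1ccccc1)c1ccccc1 | intermediate
22 | tert-butyldimethylsilyl ether of ring-trans (1′R,9′S)-caryophylla-4′,8′(13′)-dien-12′-ol (C3′ and C6′ anti across C4′=C5′) | CC(C)(C)[Si](C)(C)OC/C1=C\CCC(=C)[C@H]2CC(C)(C)[C@@H]2CC1 | intermediate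
23 | ring-trans (1′R,9′S)-caryophylla-4′,8′(13′)-dien-12′-ol (12′-hydroxy-β-caryophyllene; 4′Z by CIP because CH2OH outranks C3′) | OC/C1=C\CCC(=C)[C@H]2CC(C)(C)[C@@H]2CC1 | intermediate
24 | ring-trans (1′R,9′S)-caryophylla-4′,8′(13′)-dien-12′-al | O=C/C1=C\CCC(=C)[C@H]2CC(C)(C)[C@@H]2CC1 | intermediate
25 | bis-aldehyde adduct (4S,5R,9S,10R,12R; 1′R,4′S,5′S,9′S): cyclohexene C4′–C5′–C15–C14=C13–C12 trans-fused to the nine-membered ring, CHO on C4 (C19) and on C4′ (C12′) | C=C1CC[C@H]2CC=C(C)[C@@H](C[C@H]3C(=C)CC[C@@H]4[C@]3(C)CCC[C@]4(C)C=O)[C@]2(C=O)CC[C@@H]2[C@@H]1CC2(C)C | intermediate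
26 | CNP0330729.1, the 19,12′-dioic acid (4S,5R,9S,10R,12R; 1′R,4′S,5′S,9′S) | C=C1CC[C@H]2CC=C(C)[C@@H](C[C@H]3C(=C)CC[C@@H]4[C@]3(C)CCC[C@]4(C)C(=O)O)[C@]2(C(=O)O)CC[C@@H]2[C@@H]1CC2(C)C | target

**Count**

Total steps: 17. Longest linear sequence: 10 steps (steps 2–9, 16, 17).

**Steps most likely to fail**

Step 16. The two interconverting conformers of the nine-membered ring expose opposite faces of the C4′=C5′ bond, so the thermal addition may show poor facial selectivity. The hindered C12–C4′ bond may also form too slowly to outrun diene polymerisation or relaxation of 24 to the ring-cis enal. The fallback replaces substrate control by catalyst control and removes the Lewis-basic aldehyde from the diene partner; it sets out from 13 (and uses 24) and returns at 25. TBSCl/imidazole converts 13 into trans-communol tert-butyldimethylsilyl ether F1. F1 and 24 are combined in CH2Cl2 at −78 to −40 °C with a chiral oxazaborolidinium Lewis acid, (S)-3,3-diphenyl-1-(o-tolyl)tetrahydro-1H,3H-pyrrolo[1,2-c][1,3,2]oxazaborole protonated by HNTf2 (or its enantiomer, whichever is matched). The catalyst binds the formyl group of 24 and should select the reacting conformer, giving the mono-aldehyde adduct F2. Bu4NF frees the C19 alcohol (hydroxy aldehyde F3), and Dess–Martin oxidation gives 25.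

Step 6. The electrophilic enolate radical and the chain-carrying tertiary radicals may be intercepted by the conjugated diene of another molecule (oligomerisation), and the final hydrogen loss may drift toward the endocyclic isomers. In the fallback the diene is installed after the rings are made; it sets out from 3 and returns at 11. Commercial homogeraniol, (3E)-4,8-dimethylnona-3,7-dien-1-ol, is silylated (TBDPSCl, imidazole) to homogeraniol tert-butyldiphenylsilyl ether F4. SeO2/t-BuOOH oxidation of the E-methyl group gives allylic alcohol F5, and PBr3 gives allylic bromide F6. The dianion of 3 is alkylated with F6 to the silyloxy keto ester F7, which under the conditions of step 6 should give the bicyclic 12-silyloxy keto ester F8 by the same two ring closures. Bu4NF gives the primary alcohol F9, Dess–Martin oxidation the aldehyde F10, and Wittig reaction with Ph3P=C(CH3)CHO the (E)-enal F11. Methylenation with Ph3P=CH2 at −78 °C (aldehyde before the hindered C3 ketone) gives 11.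

Step 13. The phosphide may act as a base toward the epoxide (isomerisation to an allylic alcohol) or attack the hindered C5′ too slowly, and the alkoxide formed may shift the silyl group. The fallback is a stereospecific syn-elimination from a cyclic thionocarbonate (Corey–Winter olefination) in place of steps 12 and 13; it sets out from 17 and returns at 22. Aqueous NaOH in t-BuOH opens the spiro-oxirane of 17 at the primary C12′ to the 4′,5′,12′-triol F12, with C4′ and C5′ untouched. TBSCl/imidazole silylates the primary hydroxyl to give the 12′-silyloxy 4′,5′-diol F13, and 1,1′-thiocarbonyldiimidazole closes the cyclic thionocarbonate F14. 1,3-Dimethyl-2-phenyl-1,3,2-diazaphospholidine at 40 °C removes it with syn stereospecificity; with the two oxygens eclipsed, C3′ and C6′ lie anti, so the ring-trans olefin 22 should result.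

**Further compounds**

F1 | step 16 | trans-communol tert-butyldimethylsilyl ether | C=C/C(C)=C/C[C@H]1C(=C)CC[C@@H]2[C@]1(C)CCC[C@]2(C)CO[Si](C)(C)C(C)(C)C
F2 | step 16 | mono-aldehyde adduct (C19 silyl ether, 12′-al) | C=C1CC[C@H]2CC=C(C)[C@@H](C[C@H]3C(=C)CC[C@@H]4[C@]3(C)CCC[C@]4(C)CO[Si](C)(C)C(C)(C)C)[C@]2(C=O)CC[C@@H]2[C@@H]1CC2(C)C
F3 | step 16 | hydroxy aldehyde adduct (19-ol, 12′-al) | C=C1CC[C@H]2CC=C(C)[C@@H](C[C@H]3C(=C)CC[C@@H]4[C@]3(C)CCC[C@]4(C)CO)[C@]2(C=O)CC[C@@H]2[C@@H]1CC2(C)C
F4 | step 6 | homogeraniol tert-butyldiphenylsilyl ether | CC(C)=CCC/C(C)=C/CCO[Si](c1ccccc1)(c1ccccc1)C(C)(C)C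
F5 | step 6 | (2E,6E)-9-(tert-butyldiphenylsilyloxy)-2,6-dimethylnona-2,6-dien-1-ol | OC/C(C)=C/CC/C(C)=C/CCO[Si](c1ccccc1)(c1ccccc1)C(C)(C)C
F6 | step 6 | (2E,6E)-1-bromo-9-(tert-butyldiphenylsilyloxy)-2,6-dimethylnona-2,6-diene | BrC/C(C)=C/CC/C(C)=C/CCO[Si](c1ccccc1)(c1ccccc1)C(C)(C)C
F7 | step 6 | (1R,2S,5R)-8-phenylmenthyl (6E,10E)-13-(tert-butyldiphenylsilyloxy)-2,6,10-trimethyl-3-oxotrideca-6,10-dienoate | CC(C(=O)CC/C(C)=C/CC/C(C)=C/CCO[Si](c1ccccc1)(c1ccccc1)C(C)(C)C)C(=O)O[C@@H]1C[C@H](C)CC[C@H]1C(C)(C)c1ccccc1
F8 | step 6 | (1R,2S,5R)-8-phenylmenthyl 12-(tert-butyldiphenylsilyloxy)-3-oxo-13,14,15,16-tetranorlabd-8(17)-en-19-oate | CC(C)(C)[Si](c1ccccc1)(c1ccccc1)OCC[C@H]1C(=C)CC[C@@H]2[C@]1(C)CCC(=O)[C@]2(C)C(=O)O[C@@H]1C[C@H](C)CC[C@H]1C(C)(C)c1ccccc1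
F9 | step 6 | (1R,2S,5R)-8-phenylmenthyl 12-hydroxy-3-oxo-13,14,15,16-tetranorlabd-8(17)-en-19-oate | OCC[C@H]1C(=C)CC[C@@H]2[C@]1(C)CCC(=O)[C@]2(C)C(=O)O[C@@H]1C[C@H](C)CC[C@H]1C(C)(C)c1ccccc1
F10 | step 6 | (1R,2S,5R)-8-phenylmenthyl 3,12-dioxo-13,14,15,16-tetranorlabd-8(17)-en-19-oate | O=CC[C@H]1C(=C)CC[C@@H]2[C@]1(C)CCC(=O)[C@]2(C)C(=O)O[C@@H]1C[C@H](C)CC[C@H]1C(C)(C)c1ccccc1
F11 | step 6 | (1R,2S,5R)-8-phenylmenthyl (12E)-3,14-dioxo-15-norlabda-8(17),12-dien-19-oate | O=C/C(C)=C/C[C@H]1C(=C)CC[C@@H]2[C@]1(C)CCC(=O)[C@]2(C)C(=O)O[C@@H]1C[C@H](C)CC[C@H]1C(C)(C)c1ccccc1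
F12 | step 13 | (1′R,4′S,5′R,9′S)-caryophyll-8′(13′)-ene-4′,5′,12′-triol | OC[C@@]1(O)CC[C@@H]2[C@H](CC2(C)C)C(=C)CC[C@H]1O
F13 | step 13 | 12′-O-tert-butyldimethylsilyl ether of F12 | CC(C)(C)[Si](C)(C)OC[C@@]1(O)CC[C@@H]2[C@H](CC2(C)C)C(=C)CC[C@H]1O
F14 | step 13 | 4′,5′-cyclic thionocarbonate of F13 | CC(C)(C)[Si](C)(C)OC[C@@]12CC[C@@H]3[C@H](CC3(C)C)C(=C)CC[C@H]1OC(=S)O2
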